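If two rivals draw on one nucleophile, what does the ratio of their rates say?

| flask | electrophile | nucleophile | protic impurity | remark | time |
|---|---|---|---|---|---|
| blue | 0.050 M | 0.0525 M | 0.070 M | run made earlier |  |
| green | 0.050 M | 0.0525 M | 0.11 M | run made earlier |  |
| flask | 0.050 M | 0.0525 M | 0.0500 M |  | 1.5 h |

| run | time / min | electrophile / % | target / % |
|---|---|---|---|
| blue | 8.00 | 88.5 | 10.7 |
| blue | 15.0 | 82.8 | 19.3 |
| blue | 25.0 | 78.1 | 22.4 |
| blue | 40.0 | 72.3 | 26.7 |
| blue | 60.0 | 69.2 | 30.6 |
| blue | 120 | 66.5 | 34.3 |
| green | 8.00 | 88.4 | 10.6 |
| green | 20.0 | 80.6 | 17.7 |
| green | 40.0 | 76.5 | 22.9 |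
| green | 60.0 | 75.5 | 26.5 |
| green | 80.0 | 74.7 | 25.3 |
| green | 120 | 70.0 | 28.6 |

(readings scatter by 1 percentage point)

* part of the electrophile that has reacted at 1.5 h
* share of the unused nucleophile that is free and not bound as protonated nucleophile, at 1.5 h

*What do electrophile and protic impurity share?* Free nucleophile. Both steps are first order in it, so c(nucleophile) drops out of their ratio. Integrated, the logarithm of the impurity fraction left is s times that of the electrophile fraction left.

*But impurity was never read. Where does s come from?* From a balance. Blue's electrophile moves from 69.2% at 60.0 min to 66.5% at 120 min. I assume each acid set free holds one nucleophile, so each target costs two. The rest of the charge is then quenched reagent. That gives the selectivity factor s, impurity logarithm over electrophile logarithm, as 0.776.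

*And green?* Green reads 0.642. These are scattered readings under an assumption. Blue holds less impurity than green, so it stands nearer this flask, and I keep its s.

*This flask?* I carry the same assumption over: each target costs two nucleophile, and quenched reagent takes the rest of the charge. Substituting repeatedly from blue's conversion gives 38.9%, 36.6%, 37.6%. I commit to 37.1%. The bound share stays unread, so I give no figure for it.

The forecast, above my figure, gives 38% and 10%, holding that “the binding is strong but not complete”.

This flask gives 36.3% and 21.1%.

    electrophile + nucleophile → acid set free + target (k = 0.00600 M⁻¹ s⁻¹)
    nucleophile + protic impurity → quenched reagent (k = 0.00610 M⁻¹ s⁻¹)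
    nucleophile + acid set free ⇌ protonated nucleophile, settled at all times (K = 680 M⁻¹)

At 36.3%, the balance with s comes to 97.2% of the nucleophile charged. Now take the neighbour with 0.12 M of protic impurity, with s and the balance unchanged. The substitution swings wider there, so I average each new value with the old one, starting from 37.1%. It passes 26.7% and stands at 26.7%. The neighbour flask gives 26.1% at 1.5 h, with 18.0% of its unused nucleophile free.

The readings are calculated for substances that don't exist; the scatter is artificial.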